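**Plan**

- Retrosynthesis: ring C is cut at O1–C2 and C2–C3 (flavonol → 2′-hydroxychalcone → A-ring acetophenone + ring-B aldehyde), the acetyl unit at C3–C4 and C4–C4a, and ring A at C8–C8a, C6–C7 and C4a–C8a, leaving a side-chain siloxyalkyne and 3-ethoxycyclobutenone.
- Enabling feature: ring A is a phloroglucinol whose three oxygens (O1 on C8a, O on C7, O on C5) must be told apart, with the C8 side chain between the C8a and C7 oxygens and para to the C5 oxygen. A ketene–siloxyalkyne benzannulation gives exactly this 2-alkyl-1,3,5-trioxygenated ring as OH/OSi/OEt with the chain already in place.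
- Forward order: (R)-limonene → C10 hydroxy ester → siloxyalkyne (the C8–CH2 bond arises in the ester homologation) → ring A (step 8) → acetyl group at C4a → chalcone with diallyl-protected 2,4-dihydroxybenzaldehyde → ring C by oxidative cyclisation → O5 de-ethylation, desilylation, deallylation.
- Stereochemistry: the only stereocentre (C2 of the hexyl chain, R) is C4 of (R)-(+)-limonene; it is carried through unchanged and no step creates a lasting new one.

Key step: step 8

Remark: ring positions use flavone numbering (O1, C2–C8a, C1′–C6′). In step names R¹ = (2R)-5-methyl-2-(prop-1-en-2-yl)-5-(triethylsilyloxy)hexyl and R² = (2R)-5-hydroxy-5-methyl-2-(prop-1-en-2-yl)hexyl. Ketene for step 7 is made by acetone pyrolysis outside the flask and led in as a gas.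

**Step 1**
Reactants: 1 (R)-(+)-limonene
Product: 3 (3R)-6-oxo-3-(prop-1-en-2-yl)heptanal, via methoxy hydroperoxide 2 (not isolated)
Conditions: O3 (1 equiv, Sudan Red 7B end-point), CH2Cl2/MeOH, NaHCO3, −78 °C; then Me2S, −78 °C → rt
Reagents that add atoms: ozone, [O-][O+]=O
Why: Ozonolysis is selective because ozone attacks the electron-rich trisubstituted ring alkene much faster than the 1,1-disubstituted isopropenyl group, and reductive work-up of the methanol-trapped carbonyl oxide gives the keto aldehyde; the limonene stereocentre is not involved and becomes C3.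

**Step 2**
Reactants: 3 (3R)-6-oxo-3-(prop-1-en-2-yl)heptanal
Product: 4 (3R)-6-oxo-3-(prop-1-en-2-yl)heptanoic acid
Conditions: NaClO2, NaH2PO4, 2-methyl-2-butene (excess), t-BuOH/H2O, 0 °C → rt
Reagents that add atoms: sodium chlorite, [Na+].[O-]Cl=O
Why: Pinnick oxidation converts the aldehyde to the acid under buffered conditions that leave the methyl ketone alone, the scavenger protects the isopropenyl group from hypochlorite, and the stereocentre is β to the carbonyl and cannot epimerise.

**Step 3**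
Reactants: 4 (3R)-6-oxo-3-(prop-1-en-2-yl)heptanoic acid
Product: 5 (3R)-6-hydroxy-6-methyl-3-(prop-1-en-2-yl)heptanoic acid
Conditions: MeMgBr (3.5 equiv), THF, −20 → 0 °C; aq. HCl to pH 3
Reagents that add atoms: methylmagnesium bromide, C[Mg]Br
Why: In this Grignard addition the first equivalent forms the unreactive magnesium carboxylate, so the excess reagent adds only to the ketone and gives the tertiary alcohol, whose carbinol carbon is not a stereocentre.

**Step 4**
Reactants: 5 (3R)-6-hydroxy-6-methyl-3-(prop-1-en-2-yl)heptanoic acid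
Product: 6 methyl (3R)-6-hydroxy-6-methyl-3-(prop-1-en-2-yl)heptanoate
Conditions: MeI, K2CO3, DMF, rt
Reagents that add atoms: iodomethane, CI
Why: SN2 O-alkylation of the potassium carboxylate gives the methyl ester needed for the homologation, and the tertiary alcohol is not alkylated under carbonate conditions.

**Step 5**
Reactants: 6 methyl (3R)-6-hydroxy-6-methyl-3-(prop-1-en-2-yl)heptanoate
Product: 7 methyl (3R)-6-methyl-3-(prop-1-en-2-yl)-6-(triethylsilyloxy)heptanoate
Conditions: TESOTf, 2,6-lutidine, CH2Cl2, −78 → 0 °C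
Reagents that add atoms: triethylsilyl trifluoromethanesulfonate, CC[Si](CC)(CC)OS(=O)(=O)C(F)(F)F
Why: Silylation with a silyl triflate and a hindered pyridine base works on hindered tertiary alcohols and masks the hydroxyl proton against the lithium bases of step 6 and against ketene capture in step 8.

**Step 6**
Reactants: 7 methyl (3R)-6-methyl-3-(prop-1-en-2-yl)-6-(triethylsilyloxy)heptanoate
Product: 10 (4R)-7-methyl-4-(prop-1-en-2-yl)-7-(triethylsilyloxy)-1-(triisopropylsilyloxy)oct-1-yne, via dibromoketone enolate 8 (not isolated), via lithium ynolate 9 (not isolated)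
Conditions: CH2Br2, LiTMP, THF, −78 °C; 7; LiHMDS; n-BuLi, −78 °C → rt; TIPSCl, −78 → 0 °C; aqueous work-up
Reagents that add atoms: dibromomethane, BrCBr; chlorotriisopropylsilane, CC(C)[Si](Cl)(C(C)C)C(C)C
Why: In this Kowalski ester homologation LiCHBr2 adds to the ester, enolate 8 undergoes bromine–lithium exchange and 1,2-shift of the alkyl group to ynolate 9, and O-silylation with the bulky TIPS chloride gives an isolable siloxyalkyne in which the ester carbon is the siloxy-bearing carbon (future C7) and the dibromomethane carbon is future C8.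

**Step 7**
Reactants: 11 ethoxyacetylene
Product: 12 3-ethoxycyclobut-2-en-1-one
Conditions: ketene (gas, from acetone pyrolysis), CH2Cl2, −20 → 0 °C
Reagents that add atoms: ketene, C=C=O
Why: Thermal [2+2] cycloaddition of ketene with the electron-rich ynol ether joins the ketene carbonyl carbon to the unsubstituted alkyne carbon and gives the vinylogous-ester cyclobutenone directly.

**Step 8**
Reactants: 10 (4R)-7-methyl-4-(prop-1-en-2-yl)-7-(triethylsilyloxy)-1-(triisopropylsilyloxy)oct-1-yne; 12 3-ethoxycyclobut-2-en-1-one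
Product: 16 5-ethoxy-2-R¹-3-(triisopropylsilyloxy)phenol, via ethoxyvinylketene 13 (not isolated), via vinylcyclobutenone 14 (not isolated), via dienylketene 15 (not isolated)
Conditions: toluene (degassed), 12 added in portions, 80 °C then 110 °C, sealed vessel, Ar
Reagents that add atoms: none
Why: Heating opens 12 by 4π-electrocyclic ring opening to ethoxyvinylketene 13, whose ketene C=C adds to siloxyalkyne 10 in a [2+2] cycloaddition (new bonds C8–C8a and C6–C7) to give vinylcyclobutenone 14; a second 4π opening gives dienylketene 15, which closes ring A by thermal disrotatory 6π-electrocyclisation (C4a–C8a, the bond that was broken in 12) and tautomerises to the phenol. The closest known reaction type is the Danheiser benzannulation of cyclobutenones with triisopropylsiloxyalkynes made by Kowalski homologation. No stereocentre is created in the product (C4 of 14 is lost on ring opening), and the side-chain centre is remote and not epimerisable. The step needs regioselectivity in the [2+2]: the ynol-ether oxygen makes the chain-bearing alkyne carbon the nucleophilic one, so it bonds to the electrophilic ketene carbonyl carbon and the chain ends up between OH and OSi, para to OEt. It also needs chemoselectivity for the polarised alkyne over the unactivated isopropenyl alkene, which the same polarisation secures. Only the dienylketene isomer with ketene and ethoxyvinyl groups cis can cyclise, and reversible opening of 14 should funnel material through it.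

**Step 9**
Reactants: 16 5-ethoxy-2-R¹-3-(triisopropylsilyloxy)phenol
Product: 17 6-ethoxy-2-hydroxy-3-R¹-4-(triisopropylsilyloxy)benzaldehyde
Conditions: MgCl2 (anhydrous), Et3N, (CH2O)n, THF, reflux; cold aq. NH4Cl
Reagents that add atoms: paraformaldehyde (as formaldehyde), C=O
Why: In this magnesium-mediated ortho-formylation (Casnati–Skattebøl) the magnesium phenoxide delivers formaldehyde to the only free ortho position, C4a, and a second formaldehyde oxidises the benzylic alkoxide to the aldehyde; C6, para to the hydroxyl, is not reached by this chelate-controlled process.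

**Step 10**
Reactants: 17 6-ethoxy-2-hydroxy-3-R¹-4-(triisopropylsilyloxy)benzaldehyde
Product: 18 3-ethoxy-2-(1-hydroxyethyl)-6-R¹-5-(triisopropylsilyloxy)phenol (carbinol epimers)
Conditions: MeMgBr (3 equiv), THF, −78 → 0 °C; aq. NH4Cl
Reagents that add atoms: methylmagnesium bromide, C[Mg]Br
Why: Grignard addition to the aldehyde, after deprotonation of the phenol, gives the secondary benzylic alcohol as an epimer mixture that does not matter because the carbinol is oxidised in the next step.

**Step 11**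
Reactants: 18 3-ethoxy-2-(1-hydroxyethyl)-6-R¹-5-(triisopropylsilyloxy)phenol
Product: 19 1-[6-ethoxy-2-hydroxy-3-R¹-4-(triisopropylsilyloxy)phenyl]ethan-1-one
Conditions: MnO2 (activated, excess), CH2Cl2, rt
Reagents that add atoms: none
Why: Activated manganese dioxide oxidises the electron-rich benzylic alcohol selectively to the o-hydroxyacetophenone without touching the phenol, the alkene or the silyl ethers.

**Step 12**
Reactants: 19 1-[6-ethoxy-2-hydroxy-3-R¹-4-(triisopropylsilyloxy)phenyl]ethan-1-one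
Product: 20 1-[4-(allyloxy)-6-ethoxy-2-hydroxy-3-R¹-phenyl]ethan-1-one
Conditions: TBAF (1.1 equiv), allyl bromide (2 equiv), THF, 0 °C → rt
Reagents that add atoms: allyl bromide, C=CCBr
Why: Fluoride cleaves the aryl silyl ether para to the acetyl group much faster than the hindered tertiary alkyl TES ether, and the resulting tetrabutylammonium phenoxide is allylated in situ (Williamson ether synthesis), while the C8a hydroxyl stays free because it is hydrogen-bonded to the ketone; the base-labile TIPS group is thus replaced by one that survives steps 14 and 15.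

**Step 13**
Reactants: 21 2,4-dihydroxybenzaldehyde
Product: 22 2,4-bis(allyloxy)benzaldehyde
Conditions: allyl bromide (2.5 equiv), K2CO3, DMF, 60 °C
Reagents that add atoms: allyl bromide, C=CCBr
Why: Williamson etherification of both phenols gives the base-stable ring-B aldehyde, whose allyl groups can later be removed without acid.

**Step 14**
Reactants: 20 1-[4-(allyloxy)-6-ethoxy-2-hydroxy-3-R¹-phenyl]ethan-1-one; 22 2,4-bis(allyloxy)benzaldehyde
Product: 23 (E)-1-[4-(allyloxy)-6-ethoxy-2-hydroxy-3-R¹-phenyl]-3-[2,4-bis(allyloxy)phenyl]prop-2-en-1-one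
Conditions: KOH, EtOH, rt
Reagents that add atoms: none
Why: Claisen–Schmidt condensation of the acetophenone enolate with the non-enolisable aldehyde, followed by E1cB dehydration, gives the (E)-2′-hydroxychalcone; allyl ethers and the tertiary silyl ether are stable to alcoholic hydroxide.

**Step 15**
Reactants: 23 (E)-1-[4-(allyloxy)-6-ethoxy-2-hydroxy-3-R¹-phenyl]-3-[2,4-bis(allyloxy)phenyl]prop-2-en-1-one
Product: 25 7-(allyloxy)-2-[2,4-bis(allyloxy)phenyl]-5-ethoxy-3-hydroxy-8-R¹-4H-chromen-4-one, via dihydroflavonol 24 (not isolated)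
Conditions: 30% H2O2, aq. NaOH, MeOH/THF, 0 °C → rt
Reagents that add atoms: hydrogen peroxide, OO
Why: In the Algar–Flynn–Oyamada reaction alkaline hydrogen peroxide oxidises and cyclises the 2′-hydroxychalcone phenoxide to dihydroflavonol 24 (6-endo closure of ring C through O1–C2), which is dehydrogenated in situ to the flavonol; the unactivated isopropenyl and allyl alkenes do not react with the nucleophilic oxidant.

**Step 16**
Reactants: 25 7-(allyloxy)-2-[2,4-bis(allyloxy)phenyl]-5-ethoxy-3-hydroxy-8-R¹-4H-chromen-4-one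
Product: 26 7-(allyloxy)-2-[2,4-bis(allyloxy)phenyl]-3,5-dihydroxy-8-R¹-4H-chromen-4-one
Conditions: MgI2·OEt2 (4 equiv), THF/toluene, 70 °C; aq. NH4Cl
Reagents that add atoms: none
Why: In this chelation-assisted ether cleavage magnesium bridges the C4 carbonyl and O5 and iodide removes the ethyl group by SN2, a neutral method known to dealkylate 5-alkoxyflavonoids while sparing an acid-sensitive C8 prenyl-type chain; the non-chelating allyl ethers and the hindered silyl ether should be left alone.

**Step 17**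
Reactants: 26 7-(allyloxy)-2-[2,4-bis(allyloxy)phenyl]-3,5-dihydroxy-8-R¹-4H-chromen-4-one
Product: 27 7-(allyloxy)-2-[2,4-bis(allyloxy)phenyl]-3,5-dihydroxy-8-R²-4H-chromen-4-one
Conditions: HF·pyridine, pyridine, THF, 0 °C → rt
Reagents that add atoms: none
Why: Fluoride-driven desilylation with pyridine-buffered HF cleaves the tertiary triethylsilyl ether without ionising the tertiary alcohol or protonating the isopropenyl group.

**Step 18**
Reactants: 27 7-(allyloxy)-2-[2,4-bis(allyloxy)phenyl]-3,5-dihydroxy-8-R²-4H-chromen-4-one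
Product: 28 kushenol G
Conditions: Pd(PPh3)4 (cat.), morpholine (excess), THF, rt, Ar
Reagents that add atoms: none
Why: In this Tsuji–Trost deallylation Pd(0) ionises the three aryl allyl ethers to π-allyl complexes that morpholine traps, a neutral last step that leaves the isopropenyl group, the tertiary alcohol and the flavonol untouched.

**Compound list**

1 | (R)-(+)-limonene | C=C(C)[C@@H]1CCC(C)=CC1 | starting material
2 | (3R)-6-hydroperoxy-6-methoxy-3-(prop-1-en-2-yl)heptanal (methanol-trapped carbonyl oxide, epimers at C6, not isolated) | C=C(C)[C@H](CCC(C)(OC)OO)CC=O | intermediate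
3 | (3R)-6-oxo-3-(prop-1-en-2-yl)heptanal | C=C(C)[C@H](CCC(C)=O)CC=O | intermediate
4 | (3R)-6-oxo-3-(prop-1-en-2-yl)heptanoic acid | C=C(C)[C@H](CCC(C)=O)CC(=O)O | intermediate
5 | (3R)-6-hydroxy-6-methyl-3-(prop-1-en-2-yl)heptanoic acid | C=C(C)[C@H](CCC(C)(C)O)CC(=O)O | intermediate
6 | methyl (3R)-6-hydroxy-6-methyl-3-(prop-1-en-2-yl)heptanoate | C=C(C)[C@H](CCC(C)(C)O)CC(=O)OC | intermediate
7 | methyl (3R)-6-methyl-3-(prop-1-en-2-yl)-6-(triethylsilyloxy)heptanoate | C=C(C)[C@H](CCC(C)(C)O[Si](CC)(CC)CC)CC(=O)OC | intermediate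
8 | lithium enolate of (4R)-1,1-dibromo-7-methyl-4-(prop-1-en-2-yl)-7-(triethylsilyloxy)octan-2-one (not isolated) | C=C(C)[C@H](CCC(C)(C)O[Si](CC)(CC)CC)CC([O-])=C(Br)Br.[Li+] | intermediate
9 | lithium (4R)-7-methyl-4-(prop-1-en-2-yl)-7-(triethylsilyloxy)oct-1-yn-1-olate (not isolated) | C=C(C)[C@H](CCC(C)(C)O[Si](CC)(CC)CC)CC#C[O-].[Li+] | intermediate
10 | (4R)-7-methyl-4-(prop-1-en-2-yl)-7-(triethylsilyloxy)-1-(triisopropylsilyloxy)oct-1-yne | C=C(C)[C@H](CCC(C)(C)O[Si](CC)(CC)CC)CC#CO[Si](C(C)C)(C(C)C)C(C)C | intermediate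
11 | ethoxyacetylene | C#COCC | starting material
12 | 3-ethoxycyclobut-2-en-1-one | CCOC1=CC(=O)C1 | intermediate
13 | 3-ethoxybuta-1,3-dien-1-one (ethoxyvinylketene, not isolated) | C=C(OCC)C=C=O | intermediate
14 | 4-(1-ethoxyvinyl)-2-[(2R)-5-methyl-2-(prop-1-en-2-yl)-5-(triethylsilyloxy)hexyl]-3-(triisopropylsilyloxy)cyclobut-2-en-1-one (not isolated) | C=C(C)[C@H](CCC(C)(C)O[Si](CC)(CC)CC)CC1=C(O[Si](C(C)C)(C(C)C)C(C)C)C(C(=C)OCC)C1=O | intermediate
15 | 5-ethoxy-2-[(2R)-5-methyl-2-(prop-1-en-2-yl)-5-(triethylsilyloxy)hexyl]-3-(triisopropylsilyloxy)hexa-1,3,5-trien-1-one (ketene and ethoxyvinyl cis, not isolated) | C=C(C)[C@H](CCC(C)(C)O[Si](CC)(CC)CC)CC(=C=O)/C(O[Si](C(C)C)(C(C)C)C(C)C)=C\C(=C)OCC | intermediate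
16 | 5-ethoxy-2-[(2R)-5-methyl-2-(prop-1-en-2-yl)-5-(triethylsilyloxy)hexyl]-3-(triisopropylsilyloxy)phenol | C=C(C)[C@H](CCC(C)(C)O[Si](CC)(CC)CC)Cc1c(O)cc(OCC)cc1O[Si](C(C)C)(C(C)C)C(C)C | intermediate
17 | 6-ethoxy-2-hydroxy-3-[(2R)-5-methyl-2-(prop-1-en-2-yl)-5-(triethylsilyloxy)hexyl]-4-(triisopropylsilyloxy)benzaldehyde | C=C(C)[C@H](CCC(C)(C)O[Si](CC)(CC)CC)Cc1c(O)c(C=O)c(OCC)cc1O[Si](C(C)C)(C(C)C)C(C)C | intermediate
18 | 3-ethoxy-2-(1-hydroxyethyl)-6-[(2R)-5-methyl-2-(prop-1-en-2-yl)-5-(triethylsilyloxy)hexyl]-5-(triisopropylsilyloxy)phenol (carbinol epimers) | C=C(C)[C@H](CCC(C)(C)O[Si](CC)(CC)CC)Cc1c(O)c(C(C)O)c(OCC)cc1O[Si](C(C)C)(C(C)C)C(C)C | intermediate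
19 | 1-{6-ethoxy-2-hydroxy-3-[(2R)-5-methyl-2-(prop-1-en-2-yl)-5-(triethylsilyloxy)hexyl]-4-(triisopropylsilyloxy)phenyl}ethan-1-one | C=C(C)[C@H](CCC(C)(C)O[Si](CC)(CC)CC)Cc1c(O)c(C(C)=O)c(OCC)cc1O[Si](C(C)C)(C(C)C)C(C)C | intermediate
20 | 1-{4-(allyloxy)-6-ethoxy-2-hydroxy-3-[(2R)-5-methyl-2-(prop-1-en-2-yl)-5-(triethylsilyloxy)hexyl]phenyl}ethan-1-one | C=C(C)[C@H](CCC(C)(C)O[Si](CC)(CC)CC)Cc1c(O)c(C(C)=O)c(OCC)cc1OCC=C | intermediate
21 | 2,4-dihydroxybenzaldehyde | O=Cc1ccc(O)cc1O | starting material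
22 | 2,4-bis(allyloxy)benzaldehyde | O=Cc1ccc(OCC=C)cc1OCC=C | intermediate
23 | (E)-1-{4-(allyloxy)-6-ethoxy-2-hydroxy-3-[(2R)-5-methyl-2-(prop-1-en-2-yl)-5-(triethylsilyloxy)hexyl]phenyl}-3-[2,4-bis(allyloxy)phenyl]prop-2-en-1-one | C=C(C)[C@H](CCC(C)(C)O[Si](CC)(CC)CC)Cc1c(O)c(C(=O)/C=C/c2ccc(OCC=C)cc2OCC=C)c(OCC)cc1OCC=C | intermediate
24 | 7-(allyloxy)-2-[2,4-bis(allyloxy)phenyl]-5-ethoxy-3-hydroxy-8-[(2R)-5-methyl-2-(prop-1-en-2-yl)-5-(triethylsilyloxy)hexyl]chroman-4-one (trans at C2/C3, both antipodes, not isolated) | C=C(C)[C@H](CCC(C)(C)O[Si](CC)(CC)CC)Cc1c(OCC=C)cc(OCC)c2c1OC(c1ccc(OCC=C)cc1OCC=C)C(O)C2=O | intermediate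
25 | 7-(allyloxy)-2-[2,4-bis(allyloxy)phenyl]-5-ethoxy-3-hydroxy-8-[(2R)-5-methyl-2-(prop-1-en-2-yl)-5-(triethylsilyloxy)hexyl]-4H-chromen-4-one | C=C(C)[C@H](CCC(C)(C)O[Si](CC)(CC)CC)Cc1c(OCC=C)cc(OCC)c2c(=O)c(O)c(-c3ccc(OCC=C)cc3OCC=C)oc12 | intermediate
26 | 7-(allyloxy)-2-[2,4-bis(allyloxy)phenyl]-3,5-dihydroxy-8-[(2R)-5-methyl-2-(prop-1-en-2-yl)-5-(triethylsilyloxy)hexyl]-4H-chromen-4-one | C=C(C)[C@H](CCC(C)(C)O[Si](CC)(CC)CC)Cc1c(OCC=C)cc(O)c2c(=O)c(O)c(-c3ccc(OCC=C)cc3OCC=C)oc12 | intermediate
27 | 7-(allyloxy)-2-[2,4-bis(allyloxy)phenyl]-3,5-dihydroxy-8-[(2R)-5-hydroxy-5-methyl-2-(prop-1-en-2-yl)hexyl]-4H-chromen-4-one | C=C(C)[C@H](CCC(C)(C)O)Cc1c(OCC=C)cc(O)c2c(=O)c(O)c(-c3ccc(OCC=C)cc3OCC=C)oc12 | intermediate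
28 | kushenol G: 2-(2,4-dihydroxyphenyl)-3,5,7-trihydroxy-8-[(2R)-5-hydroxy-5-methyl-2-(prop-1-en-2-yl)hexyl]-4H-chromen-4-one | C=C(C)[C@H](CCC(C)(C)O)Cc1c(O)cc(O)c2c(=O)c(O)c(-c3ccc(O)cc3O)oc12 | target

**Step count and risks**

Total steps: 18. Longest linear sequence: 16 (steps 1–6, 8–12, 14–18).

Step 8 (benzannulation). Thermal opening of the vinylogous-ester cyclobutenone 12 may be slower than decomposition of the siloxyalkyne, and the ketene may oligomerise or acylate the phenol as it forms. The fallback sets out from 10 and rejoins at 14, and so at 16. Ethyl (E)-3-ethoxybut-2-enoate is saponified (LiOH, THF/H2O) to (E)-3-ethoxybut-2-enoic acid F1, which oxalyl chloride/cat. DMF converts into (E)-3-ethoxybut-2-enoyl chloride F2. Slow addition of F2 to 10 and Et3N in toluene at 0 °C → rt generates the same ethoxyvinylketene 13 by 1,4-dehydrochlorination, so the [2+2] adduct 14 forms without any cyclobutenone opening. Crude 14 is then thermolysed on its own (toluene, 80–110 °C) to 16.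

Step 15 (oxidative cyclisation). Ring closure through Cα of the epoxy ketone (5-exo) in place of Cβ, which the C6′ ethoxy group favours, would divert material to the aurone, and the electron-rich ring B may slow the nucleophilic epoxidation. The fallback sets out from 23 and rejoins at 24, and so at 25. Chalcone 23 is first cyclised with NaOAc in refluxing EtOH to the flavanone F3 (6-endo oxa-Michael addition, so O1–C2 is fixed before C3 is oxidised). Soft enolisation with TMSOTf/Et3N (CH2Cl2, 0 °C) gives the 4-(trimethylsilyloxy)-2H-chromene F4. Rubottom oxidation (mCPBA 1 equiv, NaHCO3, CH2Cl2, −40 °C) then gives dihydroflavonol 24, which is dehydrogenated to 25 with alkaline H2O2 as in the second stage of step 15.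

Step 16 (O5 de-ethylation). SN2 attack of iodide on an ethyl group is slower than on methyl, so forcing conditions could let adventitious HI protonate the isopropenyl group (hydroiodination or chroman-forming cyclisation) or strip the silyl and allyl ethers early. The fallback sets out from 25 and rejoins at 28; it reverses the order and avoids the Lewis acid. HF·pyridine removes the TES group to give the triallyl 5-O-ethyl flavonol F5, and Pd(PPh3)4/morpholine gives 5-O-ethylkushenol G F6. The ethyl ether is then cleaved by nucleophilic dealkylation with LiCl in DMF (150–160 °C, microwave), in which chloride attacks the ethyl group and the hydrogen-bonded peri-carbonyl phenoxide leaves, to give 28.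

**Further compounds**

F1 | step 8 | (E)-3-ethoxybut-2-enoic acid | CCO/C(C)=C/C(=O)O
F2 | step 8 | (E)-3-ethoxybut-2-enoyl chloride | CCO/C(C)=C/C(=O)Cl
F3 | step 15 | 7-(allyloxy)-2-[2,4-bis(allyloxy)phenyl]-5-ethoxy-8-[(2R)-5-methyl-2-(prop-1-en-2-yl)-5-(triethylsilyloxy)hexyl]chroman-4-one (both C2 epimers) | C=C(C)[C@H](CCC(C)(C)O[Si](CC)(CC)CC)Cc1c(OCC=C)cc(OCC)c2c1OC(c1ccc(OCC=C)cc1OCC=C)CC2=O
F4 | step 15 | 7-(allyloxy)-2-[2,4-bis(allyloxy)phenyl]-5-ethoxy-8-[(2R)-5-methyl-2-(prop-1-en-2-yl)-5-(triethylsilyloxy)hexyl]-4-(trimethylsilyloxy)-2H-chromene | C=C(C)[C@H](CCC(C)(C)O[Si](CC)(CC)CC)Cc1c(OCC=C)cc(OCC)c2c1OC(c1ccc(OCC=C)cc1OCC=C)C=C2O[Si](C)(C)C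
F5 | step 16 | 7-(allyloxy)-2-[2,4-bis(allyloxy)phenyl]-5-ethoxy-3-hydroxy-8-[(2R)-5-hydroxy-5-methyl-2-(prop-1-en-2-yl)hexyl]-4H-chromen-4-one | C=C(C)[C@H](CCC(C)(C)O)Cc1c(OCC=C)cc(OCC)c2c(=O)c(O)c(-c3ccc(OCC=C)cc3OCC=C)oc12
F6 | step 16 | 5-O-ethylkushenol G: 2-(2,4-dihydroxyphenyl)-5-ethoxy-3,7-dihydroxy-8-[(2R)-5-hydroxy-5-methyl-2-(prop-1-en-2-yl)hexyl]-4H-chromen-4-one | C=C(C)[C@H](CCC(C)(C)O)Cc1c(O)cc(OCC)c2c(=O)c(O)c(-c3ccc(O)cc3O)oc12
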